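## Structural features

Dihydroptychantol A is a macrocyclic bis(bibenzyl) with no stereocentre. Four benzene rings are held in an 18-membered ring by two diaryl ether oxygens (ring D to ring A, ring B to ring C) and two CH2–CH2 bridges (ring A to ring B, ring C to ring D). Ring A carries its ether oxygen, the bridge carbon ortho to it and a free OH para to it. Ring B carries a free OH ortho to its ether oxygen and para to its bridge carbon. Ring C is a para-phenylene and ring D a meta-phenylene. The fragile parts are the two electron-rich phenols (ring B is a catechol monoether), which are easily oxidised, and the four benzylic CH2 groups. The real difficulty is closing the 18-membered ring with the correct oxygenation pattern and without oligomerisation. The key step exploits ring C: its C1 bears the ring B oxygen and its C4 bears the bridge carbon to ring D. That 1,4 pattern is what a 2-aryloxybuta-1,3-diene gives with an acyl-activated terminal alkyne, so ring C can be made in the ring-closing event itself, and the acyl carbon becomes the bridge carbon.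

## Logic of the disconnections

22 to 19: the two benzyl–oxygen bonds are restored and the bridge carbon next to ring C is raised to a ketone. The benzyl ethers shield both phenols from the oxidants and organometallic reagents used earlier, and the ketone is the group that activates the alkyne in the ring closure. The gain is that one hydrogenation removes all three groups. The demand is complete hydrogenolysis of the benzylic C–O bond without reduction of the arenes.

19 to 18: ring C is taken back to its 1,4-cyclohexadiene by adding two hydrogens. This is the oxidation level that a diene–alkyne cycloaddition delivers. The demand is a mild dehydrogenation that spares benzyl ethers and benzylic CH2 groups.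

18 to 17: the two carbon–carbon bonds between the diene termini and the alkyne carbons are cut. This opens ring C and the macrocycle together and leaves an open chain of three arenes. The forward step must be para-selective and must run intramolecularly.

17 back to 13 (through 16, 15 and 14): the ynone is taken back to the carbinol, the bond from the carbinol carbon to the alkyne is cut, the aldehyde is taken back to the primary alcohol and this to its silyl ether. The ynone is too electrophilic to carry, and an alkyne cannot be present when the diene is made with a titanium methylidene. Every reagent used after 13 must therefore be non-acidic, and the enolisable aldehyde 15 must be used without delay.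

13 to 12, then to 10 and 11: the terminal C=CH2 on the oxygen-bearing diene carbon is traced to an ester C=O, and the acyl–oxygen bond is then cut. The sensitive diene becomes a phenol and a commodity acid chloride. The ester must be the only carbonyl group present, which is why the ring D chain is a silyl ether at this stage.

10 to 9, then to 5 and 8: the CH2–CH2 bridge between rings A and B is unsaturated and the C=C bond is cut into an aldehyde and a phosphonium salt. The molecule falls into two halves of similar size. The reduction must spare benzyl ethers, which calls for diimide, and the olefin geometry is irrelevant.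

8 to 7 to 6: the carbon–phosphorus bond and then the benzylic C–OH are traced to the aldehyde. No protection of the phenol is needed.

5 to 4, then to 2 and 3: the silicon–oxygen bond is cut, then the diaryl ether bond between the bromine-bearing carbon of ring A and the ring D oxygen. The ortho formyl group activates the bromide. The phenol must be arylated in preference to the primary alcohol.

2 to 1: the benzyl–oxygen bond on ring A is cut. This is a routine etherification.

## Other disconnections considered

Alternative 1: The cut is the bond between C4 of ring A and the ring D oxygen, with ring A held as a cyclohexenone.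
- Forward step: Pd(PPh3)4 (zerovalent palladium) would ionise the allylic methyl carbonate of the open-chain enone A1. The ring D phenoxide would then attack the allyl terminus that lies gamma to the ketone and close the 18-membered ring as the racemic enone A2.
- In its favour: the step is catalytic, near neutral and run at room temperature. Loss of CO2 makes it irreversible, and a phenoxide is a good partner for a π-allyl complex. Rings B, C and D stay aromatic and robust throughout.
- Against it: the π-allyl unit carries an acyl group and can collapse by β-hydride elimination to a dienone that tautomerises to a phenol before the ether forms. After ring closure, ring A must be dehydrogenated to reach A6, the same methyl ether that Alternative 3 delivers. In A2 the aryloxy group is allylic, so enolisation followed by loss of the ring D phenoxide would aromatise ring A by elimination and reopen the macrocycle. The stereocentre at C4 is made only to be destroyed, ring A of A1 needs its own synthesis, and a final O-demethylation is required.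
- Comparison: both plans make one ring in non-aromatic form and aromatise it later. In 18 no leaving group sits on an sp3 carbon, so dehydrogenation is the only route to the arene; A2 has a competing eliminative route. On mechanism the alternative is the better of the two, because it is milder than a thermal cycloaddition of two sensitive π systems. Both have a regiochemical question (allyl terminus against para or meta). On step economy the chosen plan should be shorter before ring closure and equal after it (two operations each).

Alternative 2: The cut is the ether bond between the ring B carbon ortho to its hydroxyl group and the ring C oxygen.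
- Forward step: Tl(NO3)3·3H2O (trivalent thallium) in methanol would oxidise the 2,6-dibromophenol of the open-chain compound A3. The 2,6-dichlorophenol oxygen would add to a bromine-bearing ortho carbon, and zinc in acetic acid would restore the phenol with loss of that bromine, giving the macrocycle A4.
- In its favour: all four rings are aromatic from the start and the intermediates are robust. The cyclisation sets the ortho-oxygenated pattern of ring B directly. The halogenated phenol building blocks are commodity chemicals. One final hydrogenolysis over Pd/C with base would remove the remaining bromine, both chlorines and the benzyl group.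
- Against it: the oxidant is stoichiometric and highly toxic. The other electron-rich rings, above all the alkoxy-substituted ring A, may compete for the oxidant. Four halogen atoms are carried only as blocking and directing groups. A3 contains two bibenzyl bridges, so two olefination and reduction sequences are needed against one in the chosen plan.
- Comparison: on robustness of intermediates this alternative is the better one, since nothing in it is as labile as the dienyl ether and the ynone of 17. On the last step it is the equal of the chosen plan (one hydrogenation). On mechanism its regiochemistry rests on blocking groups and oxidation potentials, whereas the cycloaddition uses frontier-orbital polarisation and needs no auxiliary atoms. The overall step count should be comparable; the chosen plan wins on atom economy and avoids thallium.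

Alternative 3: The cut is the bond between the ring A carbon ortho to the ether oxygen and its benzylic bridge carbon.
- Forward step: in the 17-membered quinol ether A5 the bridge carbon and the ring D oxygen both sit on the quaternary carbon of a cyclohexa-2,5-dienone. CF3CO2H or BF3·OEt2 would trigger a dienone–phenol rearrangement in which the bridge carbon shifts to the neighbouring ring carbon, giving the 18-membered methyl ether A6.
- In its favour: the step is an isomerisation driven by aromatisation. The oxygen that stays behind stabilises the cation at the migration origin, so alkyl migration is the expected course. Ring A emerges with the correct 1,2,4 pattern and needs no later oxidation.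
- Against it: A5 itself requires a macrocyclising oxidative dearomatisation in which an oxidisable phenol must attack the para carbon of a 4-alkylphenol. That step is less secure than the rearrangement. Under acid, ionisation of the aryloxy group (ring opening) and aryloxy migration compete with the shift of a primary alkyl group, which is only a moderate migrating group. An O-demethylation remains.
- Comparison: on atom economy the two key steps are equal, since both are isomerisations. The alternative is better in that its key step yields the arene directly, whereas 18 needs DDQ. On mechanism the cycloaddition closes the large ring and the six-membered ring in one event; the alternative moves the difficult macrocyclisation to an earlier oxidative step. The step count after the key step is similar, but the way to A5 should be longer and less predictable than the way to 17.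

Key step: step 14

Remark: the carbinol carbons of 16 and 21 are racemic and transient, 9 is an E/Z mixture that converges in step 7, and the target has no stereocentre, so no stereocontrol is planned. The connectivity of 17 and 18 was checked ring by ring against the target and stands as drawn.

## Steps

Step 1
Reactants: 1 2-bromo-5-hydroxybenzaldehyde
Product: 2 5-(benzyloxy)-2-bromobenzaldehyde
Conditions: BnBr, K2CO3, DMF, rt
Reagents that add atoms: benzyl bromide, BrCc1ccccc1
Why: Williamson etherification of a phenoxide with a benzylic bromide; the aldehyde and the aryl bromide are inert.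

Step 2
Reactants: 2 5-(benzyloxy)-2-bromobenzaldehyde; 3 2-(3-hydroxyphenyl)ethanol
Product: 4 5-(benzyloxy)-2-[3-(2-hydroxyethyl)phenoxy]benzaldehyde
Conditions: CuI (cat.), N,N-dimethylglycine·HCl (cat.), Cs2CO3, 1,4-dioxane, 90 °C
Reagents that add atoms: none
Why: Ligand-accelerated Ullmann diaryl ether synthesis; the bromide is activated by the ortho formyl group, and under carbonate base only the phenol is deprotonated and arylated, not the primary alcohol.

Step 3
Reactants: 4 5-(benzyloxy)-2-[3-(2-hydroxyethyl)phenoxy]benzaldehyde
Product: 5 5-(benzyloxy)-2-[3-(2-{[tert-butyl(diphenyl)silyl]oxy}ethyl)phenoxy]benzaldehyde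
Conditions: TBDPSCl, imidazole, DMF, rt
Reagents that add atoms: tert-butyl(chloro)diphenylsilane, CC(C)(C)[Si](Cl)(c1ccccc1)c1ccccc1
Why: Silylation of the only hydroxyl group; the TBDPS ether is chosen because it should survive the weakly acidic diimide step and the later methylenation.

Step 4
Reactants: 6 4-(benzyloxy)-3-hydroxybenzaldehyde
Product: 7 2-(benzyloxy)-5-(hydroxymethyl)phenol
Conditions: NaBH4, MeOH, 0 °C
Reagents that add atoms: none
Why: Borohydride reduction of an aromatic aldehyde; the phenol and the benzyl ether are unaffected.

Step 5
Reactants: 7 2-(benzyloxy)-5-(hydroxymethyl)phenol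
Product: 8 [4-(benzyloxy)-3-hydroxybenzyl](triphenyl)phosphonium bromide
Conditions: PPh3·HBr, MeCN, reflux
Reagents that add atoms: triphenylphosphine hydrobromide, Br.c1ccc(cc1)P(c1ccccc1)c1ccccc1
Why: The para-benzyloxy group lets the benzylic alcohol ionise under these mildly acidic conditions and PPh3 captures the benzylic electrophile; this is a standard direct route to hydroxybenzyl phosphonium salts and needs no phenol protection.

Step 6
Reactants: 5 5-(benzyloxy)-2-[3-(2-{[tert-butyl(diphenyl)silyl]oxy}ethyl)phenoxy]benzaldehyde; 8 [4-(benzyloxy)-3-hydroxybenzyl](triphenyl)phosphonium bromide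
Product: 9 2-(benzyloxy)-5-{2-[5-(benzyloxy)-2-(3-{2-[(tert-butyldiphenylsilyl)oxy]ethyl}phenoxy)phenyl]ethenyl}phenol, mixture of E and Z isomers
Conditions: K2CO3, 18-crown-6 (cat.), THF, reflux
Reagents that add atoms: none
Why: Wittig olefination with a semi-stabilised benzylic ylide formed in situ; the phenoxide is meta to the ylide carbon and not conjugated with it, and the E/Z mixture does not matter because the double bond is reduced next.

Step 7
Reactants: 9 the stilbene (E/Z mixture)
Product: 10 2-(benzyloxy)-5-{2-[5-(benzyloxy)-2-(3-{2-[(tert-butyldiphenylsilyl)oxy]ethyl}phenoxy)phenyl]ethyl}phenol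
Conditions: TsNHNH2, NaOAc, THF–H2O, reflux
Reagents that add atoms: none
Why: Diimide generated in situ delivers H2 to the unpolarised stilbene double bond by concerted syn transfer and leaves benzyl ethers, silyl ether and arenes untouched, which catalytic hydrogenation would not guarantee.

Step 8
Reactants: 10 the bibenzyl phenol; 11 acryloyl chloride
Product: 12 2-(benzyloxy)-5-{2-[5-(benzyloxy)-2-(3-{2-[(tert-butyldiphenylsilyl)oxy]ethyl}phenoxy)phenyl]ethyl}phenyl prop-2-enoate
Conditions: Et3N, CH2Cl2, −20 → 0 °C
Reagents that add atoms: none
Why: O-Acylation of the only free hydroxyl group with an acid chloride; the low temperature and short contact time limit amine addition to the acrylate.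

Step 9
Reactants: 12 the aryl acrylate
Product: 13 {2-[3-(4-(benzyloxy)-2-{2-[4-(benzyloxy)-3-(buta-1,3-dien-2-yloxy)phenyl]ethyl}phenoxy)phenyl]ethoxy}(tert-butyl)diphenylsilane
Conditions: Cp2Ti(μ-Cl)(μ-CH2)AlMe2, pyridine (cat.), THF–PhMe, −40 → 0 °C; aq. NaOH; basic Al2O3
Reagents that add atoms: Tebbe reagent Cp2Ti(μ-Cl)(μ-CH2)AlMe2, C[Al](C)C[Ti](Cl)(C1C=CC=C1)C1C=CC=C1
Why: Tebbe methylenation: the titanium methylidene adds across the ester C=O and the oxatitanacyclobutane collapses to the enol ether; aryl esters and α,β-unsaturated esters are known to react at the carbonyl group, and the low temperature and basic work-up protect the acrylate and the acid-labile diene.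

Step 10
Reactants: 13 the silyl-protected dienyl ether
Product: 14 2-[3-(4-(benzyloxy)-2-{2-[4-(benzyloxy)-3-(buta-1,3-dien-2-yloxy)phenyl]ethyl}phenoxy)phenyl]ethanol
Conditions: Bu4NF, THF, 0 °C → rt
Reagents that add atoms: none
Why: Fluoride cleaves the Si–O bond; the basic, non-acidic medium leaves the dienyl ether and the benzyl ethers intact.

Step 11
Reactants: 14 the primary alcohol
Product: 15 [3-(4-(benzyloxy)-2-{2-[4-(benzyloxy)-3-(buta-1,3-dien-2-yloxy)phenyl]ethyl}phenoxy)phenyl]acetaldehyde
Conditions: Dess–Martin periodinane, NaHCO3, CH2Cl2, 0 °C
Reagents that add atoms: none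
Why: Dess–Martin oxidation under bicarbonate buffer stops at the aldehyde and exposes the dienyl ether to no acid; the arylacetaldehyde is used crude to limit enolisation and aldol condensation.

Step 12
Reactants: 15 the arylacetaldehyde
Product: 16 1-[3-(4-(benzyloxy)-2-{2-[4-(benzyloxy)-3-(buta-1,3-dien-2-yloxy)phenyl]ethyl}phenoxy)phenyl]but-3-yn-2-ol (racemic)
Conditions: HC≡CMgBr, THF, −78 → −20 °C; H2O
Reagents that add atoms: ethynylmagnesium bromide, C#C[Mg]Br
Why: 1,2-Addition of an alkynyl Grignard reagent to an aldehyde; the low temperature and the weakly basic acetylide favour addition over enolisation, and the racemic carbinol centre is removed in the next step.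

Step 13
Reactants: 16 the propargylic alcohol (racemic)
Product: 17 1-[3-(4-(benzyloxy)-2-{2-[4-(benzyloxy)-3-(buta-1,3-dien-2-yloxy)phenyl]ethyl}phenoxy)phenyl]but-3-yn-2-one
Conditions: Dess–Martin periodinane, NaHCO3, CH2Cl2, 0 °C; used at once
Reagents that add atoms: none
Why: Dess–Martin oxidation of a secondary propargylic alcohol to the ynone under buffered, non-nucleophilic conditions that both the terminal ynone and the dienyl ether tolerate.

Step 14
Reactants: 17 the dienyl ether ynone
Product: 18 18-membered cycloadduct, dibenzyl ether, in which ring C is a cyclohexa-1,4-diene with C1 on the ring B oxygen and C4 on the ketone carbon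
Conditions: PhMe (ca. 0.5 mM, syringe-pump addition), BHT (cat.), 110 °C, base-washed glass
Reagents that add atoms: none
Why: A thermal, concerted but asynchronous [4+2] cycloaddition of the electron-rich 2-aryloxydiene (HOMO) with the electron-poor terminal ynone (LUMO); the CH2 terminus next to the oxygen-bearing diene carbon bonds in advance to the unsubstituted alkyne carbon, so the acyl carbon ends para to the aryloxy carbon. The closest known reaction type is the Diels–Alder reaction of 2-oxygenated butadienes with acetylenic ketones, run here as a type 2 intramolecular Diels–Alder reaction (tether on C2 of the diene) in the manner of macrocyclising benzannulations used for cyclophanes. Ring C closes as a six-membered carbocycle by suprafacial addition on both partners, and the 18-membered ring closes in the same event because the 14-atom tether, which runs from the diene oxygen through rings B, A and D to the carbonyl carbon, spans the para positions of the new ring. No stereocentre is formed, since both new sp3 carbons are CH2 groups. The step needs para over meta regioselectivity, which the donor oxygen on the diene and the acyl acceptor on the alkyne secure; the meta mode would have to close a 17-membered ring against this polarisation. It also needs ring closure to outrun intermolecular addition, which the sub-millimolar concentration secures. BHT and base-washed glass guard the diene against radical polymerisation and acid-catalysed hydrolysis.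

Step 15
Reactants: 18 the cyclohexadiene cycloadduct
Product: 19 macrocyclic aryl ketone: dihydroptychantol A dibenzyl ether with a ketone at the bridge carbon on ring C
Conditions: DDQ, PhMe, 0 °C → rt (crude 18 taken on directly)
Reagents that add atoms: none
Why: DDQ abstracts hydride from a doubly allylic CH2 of the 1,4-cyclohexadiene and the cation loses a proton, so ring C aromatises; aryl benzyl ethers and the other benzylic positions are not oxidised at this temperature, and both phenols are still protected.

Step 16
Reactants: 19 the macrocyclic aryl ketone dibenzyl ether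
Product: 22 dihydroptychantol A, via debenzylated ketone 20 (not isolated), via benzylic carbinol 21 (not isolated)
Conditions: H2 (3 atm), Pd/C, AcOH–EtOAc, HClO4 (cat.), rt → 40 °C
Reagents that add atoms: none
Why: Hydrogenolysis of aryl benzyl ethers, hydrogenation of the aryl ketone and acid-assisted hydrogenolysis of the resulting benzylic carbinol are all standard on Pd/C. The carbinol is activated by the para-aryloxy group, and a dehydration to the stilbene would be hydrogenated to the same product.

## Compound list

1 | 2-bromo-5-hydroxybenzaldehyde | O=Cc1cc(O)ccc1Br | starting material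
2 | 5-(benzyloxy)-2-bromobenzaldehyde | O=Cc1cc(OCc2ccccc2)ccc1Br | intermediate
3 | 2-(3-hydroxyphenyl)ethanol | OCCc1cccc(O)c1 | starting material
4 | 5-(benzyloxy)-2-[3-(2-hydroxyethyl)phenoxy]benzaldehyde | O=Cc1cc(OCc2ccccc2)ccc1Oc1cccc(CCO)c1 | intermediate
5 | 5-(benzyloxy)-2-[3-(2-{[tert-butyl(diphenyl)silyl]oxy}ethyl)phenoxy]benzaldehyde | O=Cc1cc(OCc2ccccc2)ccc1Oc1cccc(CCO[Si](c2ccccc2)(c2ccccc2)C(C)(C)C)c1 | intermediate
6 | 4-(benzyloxy)-3-hydroxybenzaldehyde | O=Cc1ccc(OCc2ccccc2)c(O)c1 | starting material
7 | 2-(benzyloxy)-5-(hydroxymethyl)phenol | OCc1ccc(OCc2ccccc2)c(O)c1 | intermediate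
8 | [4-(benzyloxy)-3-hydroxybenzyl](triphenyl)phosphonium bromide | [Br-].Oc1cc(C[P+](c2ccccc2)(c2ccccc2)c2ccccc2)ccc1OCc1ccccc1 | intermediate
9 | 2-(benzyloxy)-5-{2-[5-(benzyloxy)-2-(3-{2-[(tert-butyldiphenylsilyl)oxy]ethyl}phenoxy)phenyl]ethenyl}phenol, E/Z mixture | CC(C)(C)[Si](OCCc1cccc(Oc2ccc(OCc3ccccc3)cc2C=Cc2ccc(OCc3ccccc3)c(O)c2)c1)(c1ccccc1)c1ccccc1 | intermediate
10 | 2-(benzyloxy)-5-{2-[5-(benzyloxy)-2-(3-{2-[(tert-butyldiphenylsilyl)oxy]ethyl}phenoxy)phenyl]ethyl}phenol | CC(C)(C)[Si](OCCc1cccc(Oc2ccc(OCc3ccccc3)cc2CCc2ccc(OCc3ccccc3)c(O)c2)c1)(c1ccccc1)c1ccccc1 | intermediate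
11 | acryloyl chloride | C=CC(=O)Cl | starting material
12 | 2-(benzyloxy)-5-{2-[5-(benzyloxy)-2-(3-{2-[(tert-butyldiphenylsilyl)oxy]ethyl}phenoxy)phenyl]ethyl}phenyl prop-2-enoate | CC(C)(C)[Si](OCCc1cccc(Oc2ccc(OCc3ccccc3)cc2CCc2ccc(OCc3ccccc3)c(OC(=O)C=C)c2)c1)(c1ccccc1)c1ccccc1 | intermediate
13 | {2-[3-(4-(benzyloxy)-2-{2-[4-(benzyloxy)-3-(buta-1,3-dien-2-yloxy)phenyl]ethyl}phenoxy)phenyl]ethoxy}(tert-butyl)diphenylsilane | CC(C)(C)[Si](OCCc1cccc(Oc2ccc(OCc3ccccc3)cc2CCc2ccc(OCc3ccccc3)c(OC(=C)C=C)c2)c1)(c1ccccc1)c1ccccc1 | intermediate
14 | 2-[3-(4-(benzyloxy)-2-{2-[4-(benzyloxy)-3-(buta-1,3-dien-2-yloxy)phenyl]ethyl}phenoxy)phenyl]ethanol | OCCc1cccc(Oc2ccc(OCc3ccccc3)cc2CCc2ccc(OCc3ccccc3)c(OC(=C)C=C)c2)c1 | intermediate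
15 | [3-(4-(benzyloxy)-2-{2-[4-(benzyloxy)-3-(buta-1,3-dien-2-yloxy)phenyl]ethyl}phenoxy)phenyl]acetaldehyde | O=CCc1cccc(Oc2ccc(OCc3ccccc3)cc2CCc2ccc(OCc3ccccc3)c(OC(=C)C=C)c2)c1 | intermediate
16 | 1-[3-(4-(benzyloxy)-2-{2-[4-(benzyloxy)-3-(buta-1,3-dien-2-yloxy)phenyl]ethyl}phenoxy)phenyl]but-3-yn-2-ol (racemic) | C#CC(O)Cc1cccc(Oc2ccc(OCc3ccccc3)cc2CCc2ccc(OCc3ccccc3)c(OC(=C)C=C)c2)c1 | intermediate
17 | 1-[3-(4-(benzyloxy)-2-{2-[4-(benzyloxy)-3-(buta-1,3-dien-2-yloxy)phenyl]ethyl}phenoxy)phenyl]but-3-yn-2-one | O(Cc1ccccc1)c1ccc(Oc2cccc(CC(=O)C#C)c2)c(CCc2ccc(OCc3ccccc3)c(OC(=C)C=C)c2)c1 | intermediate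
18 | 18-membered cycloadduct, dibenzyl ether, ring C as 1-aryloxy-4-acylcyclohexa-1,4-diene | O(Cc1ccccc1)c1ccc2c(c1)CCc1ccc(OCc3ccccc3)c(c1)OC1=CCC(=CC1)C(=O)Cc1cccc(c1)O2 | intermediate
19 | dihydroptychantol A dibenzyl ether with a ketone at the bridge carbon on ring C | O(Cc1ccccc1)c1ccc2c(c1)CCc1ccc(OCc3ccccc3)c(c1)Oc1ccc(cc1)C(=O)Cc1cccc(c1)O2 | intermediate
20 | dihydroptychantol A with a ketone at the bridge carbon on ring C | Oc1ccc2c(c1)CCc1ccc(O)c(c1)Oc1ccc(cc1)C(=O)Cc1cccc(c1)O2 | intermediate
21 | dihydroptychantol A with a hydroxyl group at the bridge carbon on ring C (racemic) | Oc1ccc2c(c1)CCc1ccc(O)c(c1)Oc1ccc(cc1)C(O)Cc1cccc(c1)O2 | intermediate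
22 | dihydroptychantol A | Oc1ccc2c(c1)CCc1ccc(O)c(c1)Oc1ccc(cc1)CCc1cccc(c1)O2 | target

## Step count and least certain steps

Total: 16 steps. Longest linear sequence: 14 steps (1 → 2 → 4 → 5 → 9 → 10 → 12 → 13 → 14 → 15 → 16 → 17 → 18 → 19 → 22). The ring B branch (6 → 7 → 8) joins at step 6.

Step 14 (key step).
- What may go wrong: intermolecular cycloaddition and oligomerisation may outrun closure of the large ring. The terminal ynone may polymerise or add adventitious nucleophiles during the long heating. The dienyl ether may hydrolyse on acidic surfaces. Regioselectivity may erode toward the meta mode because the tether is long enough to allow both.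
- Fallback: ring C is brought in as a preformed arene and the macrocycle is closed at the ring B ether by nucleophilic aromatic substitution. From 15, addition of 4-fluorophenylmagnesium bromide gives the racemic 4-fluorophenyl carbinol F1. Dess–Martin oxidation gives the 4-fluorophenyl ketone F2. Brief treatment with dilute HCl in THF hydrolyses the dienyl ether, which here serves as a phenol protecting group, to the ring B phenol F3. Cs2CO3 in DMF at high dilution then displaces the fluoride para to the ketone and returns to the route at 19.

Step 9.
- What may go wrong: the acrylate or the product diene may polymerise. The aryl ester may be cleaved by aluminium species. The dienyl ether may hydrolyse during work-up or chromatography.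
- Fallback: the diene is made by allylic etherification and elimination, without a titanium reagent. From 10, ring opening of 2-vinyloxirane by the phenol under zerovalent palladium catalysis (Pd2(dba)3 with the racemic bis(2-diphenylphosphinobenzamide) of trans-cyclohexane-1,2-diamine, CH2Cl2) should give the branched allylic ether, racemic 2-aryloxybut-3-en-1-ol F4. MsCl and Et3N give the methanesulfonate F5. E2 elimination with KOtBu in THF removes the allylic proton on the oxygen-bearing carbon and returns to the route at 13.

Step 12.
- What may go wrong: the Grignard reagent may enolise the arylacetaldehyde, followed by aldol self-condensation, so that conversion to the carbinol stays low.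
- Fallback: a non-basic organochromium addition. From 15, a Nozaki–Hiyama–Kishi-type reaction with (iodoethynyl)trimethylsilane and CrCl2 (divalent chromium chloride) in THF–DMF gives the silylated carbinol, racemic 4-(trimethylsilyl)but-3-yn-2-ol F6. K2CO3 in MeOH removes the silyl group and returns to the route at 16.

Step 16.
- What may go wrong: hydrogenolysis of the benzylic C–O bond may stall at the carbinol. Under more forcing acid the benzylic cation may alkylate one of the electron-rich rings.
- Fallback: deoxygenation and debenzylation are separated. From 19, ionic hydrogenation with Et3SiH in CF3CO2H–CH2Cl2 reduces the aryl ketone to CH2 and gives dihydroptychantol A dibenzyl ether F7. Neutral hydrogenolysis (H2, Pd/C, EtOAc–MeOH) returns to the route at 22.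

## Further compounds

F1 | step 14 | 2-[3-(4-(benzyloxy)-2-{2-[4-(benzyloxy)-3-(buta-1,3-dien-2-yloxy)phenyl]ethyl}phenoxy)phenyl]-1-(4-fluorophenyl)ethanol (racemic) | OC(Cc1cccc(Oc2ccc(OCc3ccccc3)cc2CCc2ccc(OCc3ccccc3)c(OC(=C)C=C)c2)c1)c1ccc(F)cc1
F2 | step 14 | 2-[3-(4-(benzyloxy)-2-{2-[4-(benzyloxy)-3-(buta-1,3-dien-2-yloxy)phenyl]ethyl}phenoxy)phenyl]-1-(4-fluorophenyl)ethanone | O=C(Cc1cccc(Oc2ccc(OCc3ccccc3)cc2CCc2ccc(OCc3ccccc3)c(OC(=C)C=C)c2)c1)c1ccc(F)cc1
F3 | step 14 | 2-[3-(4-(benzyloxy)-2-{2-[4-(benzyloxy)-3-hydroxyphenyl]ethyl}phenoxy)phenyl]-1-(4-fluorophenyl)ethanone | O=C(Cc1cccc(Oc2ccc(OCc3ccccc3)cc2CCc2ccc(OCc3ccccc3)c(O)c2)c1)c1ccc(F)cc1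
F4 | step 9 | 2-[2-(benzyloxy)-5-{2-[5-(benzyloxy)-2-(3-{2-[(tert-butyldiphenylsilyl)oxy]ethyl}phenoxy)phenyl]ethyl}phenoxy]but-3-en-1-ol (racemic) | CC(C)(C)[Si](OCCc1cccc(Oc2ccc(OCc3ccccc3)cc2CCc2ccc(OCc3ccccc3)c(OC(CO)C=C)c2)c1)(c1ccccc1)c1ccccc1
F5 | step 9 | methanesulfonate of F4 (racemic) | CC(C)(C)[Si](OCCc1cccc(Oc2ccc(OCc3ccccc3)cc2CCc2ccc(OCc3ccccc3)c(OC(COS(C)(=O)=O)C=C)c2)c1)(c1ccccc1)c1ccccc1
F6 | step 12 | 1-[3-(4-(benzyloxy)-2-{2-[4-(benzyloxy)-3-(buta-1,3-dien-2-yloxy)phenyl]ethyl}phenoxy)phenyl]-4-(trimethylsilyl)but-3-yn-2-ol (racemic) | C[Si](C)(C)C#CC(O)Cc1cccc(Oc2ccc(OCc3ccccc3)cc2CCc2ccc(OCc3ccccc3)c(OC(=C)C=C)c2)c1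
F7 | step 16 | dihydroptychantol A dibenzyl ether | O(Cc1ccccc1)c1ccc2c(c1)CCc1ccc(OCc3ccccc3)c(c1)Oc1ccc(cc1)CCc1cccc(c1)O2
A1 | alternative 1 | 3-{2-[3-(4-{2-(3-hydroxyphenyl)ethyl}phenoxy)-4-methoxyphenyl]ethyl}-4-[(methoxycarbonyl)oxy]cyclohex-2-en-1-one (racemic) | O=C1C=C(CCc2ccc(OC)c(Oc3ccc(CCc4cccc(O)c4)cc3)c2)C(OC(=O)OC)CC1
A2 | alternative 1 | macrocyclic 4-aryloxy-3-alkylcyclohex-2-enone, ring B methyl ether (racemic) | O=C1C=C2C(CC1)Oc1cccc(c1)CCc1ccc(cc1)Oc1cc(ccc1OC)CC2
A3 | alternative 2 | open-chain compound with 2,6-dibromophenol (ring B) and 2,6-dichlorophenol (ring C), ring A benzyl ether | O(Cc1ccccc1)c1ccc(Oc2cccc(CCc3cc(Cl)c(O)c(Cl)c3)c2)c(CCc2cc(Br)c(O)c(Br)c2)c1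
A4 | alternative 2 | macrocyclic diaryl ether with one bromine on ring B and two chlorines on ring C, ring A benzyl ether | O(Cc1ccccc1)c1ccc2c(c1)CCc1cc(Br)c(O)c(c1)Oc1c(Cl)cc(cc1Cl)CCc1cccc(c1)O2
A5 | alternative 3 | 17-membered quinol ether: 4-alkyl-4-aryloxycyclohexa-2,5-dienone, ring B methyl ether | O=C1C=CC2(C=C1)CCc1ccc(OC)c(c1)Oc1ccc(cc1)CCc1cccc(c1)O2
A6 | alternative 3 | dihydroptychantol A methyl ether at the ring B oxygen | Oc1ccc2c(c1)CCc1ccc(OC)c(c1)Oc1ccc(cc1)CCc1cccc(c1)O2
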